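**Retrosynthetic overview**
1. Target gibberellin ⇐ its 7,18-dimethyl ester ⇐ ring D closed last by SmI2 ketyl–alkyne cyclisation (C13–C16) of an 8β-propargyl 13-ketone.
2. Propargyl ketone ⇐ conjugate propargylation at C8 of a ring A/B/C enone lactone (C13=O, C8=C14).
3. Enone ⇐ ring B by addition of the C6 ester enolate to C8 of a vinylogous ester, then Stork–Danheiser transposition ⇐ C9–C10 aldol of the 3-ethoxycyclohexenone enolate onto a ring A ketone, the new alkoxide closing the 19,10-lactone on one of the two C4 esters.
4. Ring A keto acid ⇐ key step: singlet-oxygen dearomatisation of a 2-alkylfuran (its four carbons become C10, C5, C6, C7) and enantioselective iminium-catalysed 6-exo Michael closure by a tethered malonate (C4).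
5. Ring order: A → lactone → B (ring C is bought as an enone) → D.

Assumption: gibberellin numbering (C1–C19, α = face of the lactone bridge) is used for the atoms of all intermediates; the target (number 21 of the gibberellin A series) is called "the target gibberellin" throughout; 3-ethoxycyclohex-2-en-1-one and tributyl(propa-1,2-dienyl)stannane are bought.

**Step 1**
Reactants: 1 furan; 2 1-bromo-3-chloropropane
Product: 4 2-(3-chloropropyl)furan, via 2-furyllithium 3 (not isolated)
Conditions: n-BuLi, THF, −78 to 0 °C; then 2, −78 °C to rt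
Reagents that add atoms: none
Why: Furan is lithiated at C2 and the 2-furyllithium displaces bromide, the better leaving group, in an SN2 alkylation, so the chloride is kept for step 2; no stereocentre is formed.

**Step 2**
Reactants: 4 2-(3-chloropropyl)furan; 5 dimethyl malonate
Product: 6 dimethyl 2-[3-(furan-2-yl)propyl]propanedioate
Conditions: 5 (2 equiv), K2CO3, NaI (10 mol %), DMF, 70 °C
Reagents that add atoms: none
Why: Malonic ester alkylation in which the malonate anion displaces chloride through the iodide formed in situ (Finkelstein), with excess malonate suppressing dialkylation; no stereocentre is formed.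

**Step 3 (key step)**
Reactants: 6 dimethyl 2-[3-(furan-2-yl)propyl]propanedioate
Product: 9 dimethyl (2R)-3-oxo-2-(2-oxoethyl)cyclohexane-1,1-dicarboxylate, via furan endoperoxide 7 (not isolated), via Z-keto-enal 8 (not isolated)
Conditions: O2, 5,10,15,20-tetraphenylporphyrin (0.5 mol %), visible light, CH2Cl2, −78 °C; Me2S, −78 to 0 °C; then (S)-2-[diphenyl(trimethylsilyloxy)methyl]pyrrolidine (20 mol %), PhCO2H (20 mol %), 0 °C
Reagents that add atoms: dioxygen, O=O
Why: The [4+2] cycloaddition of singlet oxygen dearomatises the furan to endoperoxide 7, Me2S reduction opens it to keto-enal 8, and iminium activation by the (S)-prolinol silyl ether (after Z/E equilibration of the iminium ion) lets the tethered malonate close ring A by a 6-exo Michael addition on the face not shielded by the diphenyl(silyloxy)methyl group, which by the usual shielding model sets C5 as R (organocatalytic asymmetric intramolecular Michael addition).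

**Step 4**
Reactants: 9 dimethyl (2R)-3-oxo-2-(2-oxoethyl)cyclohexane-1,1-dicarboxylate
Product: 10 2-[(1R)-2,2-bis(methoxycarbonyl)-6-oxocyclohexyl]acetic acid
Conditions: NaClO2, NaH2PO4, 2-methylbut-2-ene, t-BuOH/H2O, 0 °C
Reagents that add atoms: sodium chlorite, [Na+].[O-]Cl=O
Why: Pinnick oxidation converts only the aldehyde under buffered, nearly neutral conditions, so the ketone, the esters and the C5 centre (α to the ketone) are untouched and the labile 1,4-keto aldehyde cannot cyclise back to a furan.

**Step 5**
Reactants: 10 2-[(1R)-2,2-bis(methoxycarbonyl)-6-oxocyclohexyl]acetic acid; 11 3-ethoxycyclohex-2-en-1-one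
Product: 14 2-[(1R,5S,8R)-5-(4-ethoxy-2-oxocyclohex-3-en-1-yl)-1-(methoxycarbonyl)-7-oxo-6-oxabicyclo[3.2.1]octan-8-yl]acetic acid (C9 epimer mixture), via lithium enolate 12 (not isolated), via aldolate 13 (not isolated)
Conditions: 11 (2.5 equiv), LiN(i-Pr)2 (2.5 equiv), THF, −78 °C; CeCl3 (2.5 equiv), −78 °C; then 10, −78 to −20 °C; AcOH
Reagents that add atoms: none
Why: Aldol addition of the kinetic α′-enolate (cerium-modified to suppress enolisation and retro-aldol) to the C10 ketone from the equatorial direction, anti to the axial C4 ester and trans to the C5 side chain, puts the new oxygen axial, where it acylates on the syn-axial C4 ester (the C7 carboxylate cannot be acylated) to give the bridged γ-lactone; this traps the adduct and fixes C10 and C4 from C5, while C9 forms as a mixture that is corrected in step 7 (aldol addition–lactonisation).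

**Step 6**
Reactants: 14 lactone acid (name as in step 5)
Product: 15 methyl (1R,5S,8R)-5-(4-ethoxy-2-oxocyclohex-3-en-1-yl)-8-(2-methoxy-2-oxoethyl)-7-oxo-6-oxabicyclo[3.2.1]octane-1-carboxylate (C9 epimer mixture)
Conditions: Me3SiCHN2, MeOH/toluene, 0 °C
Reagents that add atoms: trimethylsilyldiazomethane, C[Si](C)(C)C=[N+]=[N-]
Why: O-methylation of the carboxylic acid under neutral conditions leaves the enol ether and the lactone (prone to base-induced β-elimination from C9) untouched; no stereocentre changes.

**Step 7**
Reactants: 15 lactone diester (name as in step 6)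
Product: 18 ring A/B/C enone lactone diester (13-oxo-8(14)-ene; 19,10-lactone; 7,18-dimethyl ester; 5β-H; 6α-H; 9β-H), via ester enolate 16 (not isolated), via aldolate 17 (not isolated)
Conditions: LiN(i-Pr)2 (1.1 equiv), THF, −78 to −40 °C; then 1 M HCl, THF, 0 °C to rt, 12 h
Reagents that add atoms: water, O
Why: Kinetic deprotonation takes the unhindered CH2CO2Me and not the tertiary, neopentylic C9–H, the ester enolate closes ring B by 5-exo addition to the C8 carbonyl of the vinylogous ester, and aqueous acid hydrolyses the enol ether and dehydrates to the transposed enone (intramolecular Stork–Danheiser sequence), whose γ-centres C6 and C9 equilibrate through the dienol to the more stable 6β-ester (anti to C4) and 9β-H (C11 next to the lactone oxygen and not to the C1 methylene) arrangement.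

**Step 8**
Reactants: 18 enone lactone diester; 19 tributyl(propa-1,2-dien-1-yl)stannane
Product: 20 8β-(prop-2-yn-1-yl) 13-ketone lactone diester (19,10-lactone; 7,18-dimethyl ester; ring D not yet closed)
Conditions: 19 (2 equiv), TiCl4 (1.1 equiv), CH2Cl2, −78 °C; then H2O
Reagents that add atoms: none
Why: Lewis-acid-promoted conjugate propargylation (SE2′ reaction of the allenylstannane, Sakurai-type) attacks the ring-fusion β-carbon C8 on the face of H-9, as conjugate additions to such bicyclic enones give the cis-fused hydrindanone, which creates the C8 quaternary centre with the propargyl group β.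

**Step 9**
Reactants: 20 8β-propargyl 13-ketone lactone diester
Product: 21 target gibberellin 7,18-dimethyl ester
Conditions: SmI2 (2.5 equiv), hexamethylphosphoramide, t-BuOH, THF, −78 to 0 °C
Reagents that add atoms: none
Why: SmI2 reduces only the ketone to a ketyl radical that adds 5-exo-dig to the alkyne (the two-carbon bridge can only span the 1,3-diaxial positions, so C13 is set by C8) and the vinyl radical is reduced and protonated to the exocyclic methylene (ketyl–alkyne reductive cyclisation).

**Step 10**
Reactants: 21 target gibberellin 7,18-dimethyl ester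
Product: 22 target gibberellin
Conditions: n-PrSH, n-BuLi, hexamethylphosphoramide, 0 °C to rt; then cold 1 M HCl to pH 3
Reagents that add atoms: none
Why: The thiolate cleaves both methyl esters by SN2 attack at the methyl carbons (Bartlett–Johnson dealkylation), which spares the tertiary-alkyl lactone, the tertiary allylic alcohol and the alkene, runs at room temperature so the malonic-type C4 acid does not decarboxylate, and leaves C6 in its stable β configuration.

Stereocentres: C5 is set in step 3, C10 and C4 in step 5, C6 and C9 in step 7, C8 in step 8 and C13 in step 9. C5 is locked once C10 is no longer a ketone (after step 5), and C9 once the enone is consumed (after step 8).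

**Compound list**
1 | furan | c1ccoc1 | starting material
2 | 1-bromo-3-chloropropane | ClCCCBr | starting material
3 | 2-furyllithium | [Li]c1ccco1 | intermediate (not isolated)
4 | 2-(3-chloropropyl)furan | ClCCCc1ccco1 | intermediate
5 | dimethyl malonate | COC(=O)CC(=O)OC | starting material
6 | dimethyl 2-[3-(furan-2-yl)propyl]propanedioate | COC(=O)C(CCCc1ccco1)C(=O)OC | intermediate
7 | dimethyl 2-[3-(2,3,7-trioxabicyclo[2.2.1]hept-5-en-1-yl)propyl]propanedioate (racemic endoperoxide) | COC(=O)C(CCCC12OOC(O1)C=C2)C(=O)OC | intermediate (not isolated)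
8 | dimethyl 2-[(5Z)-4,7-dioxohept-5-en-1-yl]propanedioate | COC(=O)C(CCCC(=O)/C=C\C=O)C(=O)OC | intermediate (not isolated)
9 | dimethyl (2R)-3-oxo-2-(2-oxoethyl)cyclohexane-1,1-dicarboxylate | O=C1CCCC(C(=O)OC)(C(=O)OC)[C@H]1CC=O | intermediate
10 | 2-[(1R)-2,2-bis(methoxycarbonyl)-6-oxocyclohexyl]acetic acid | O=C1CCCC(C(=O)OC)(C(=O)OC)[C@H]1CC(=O)O | intermediate
11 | 3-ethoxycyclohex-2-en-1-one | O=C1C=C(OCC)CCC1 | starting material
12 | lithium 5-ethoxycyclohexa-1,5-dien-1-olate | [Li+].[O-]C1=CCCC(OCC)=C1 | intermediate (not isolated)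
13 | dilithium 2-[(1R,2S)-2-(4-ethoxy-2-oxocyclohex-3-en-1-yl)-6,6-bis(methoxycarbonyl)-2-oxidocyclohexyl]acetate (C9 epimers; that centre left open) | [Li+].[Li+].O=C1C=C(OCC)CCC1[C@]1([O-])CCCC(C(=O)OC)(C(=O)OC)[C@H]1CC(=O)[O-] | intermediate (not isolated)
14 | 2-[(1R,5S,8R)-5-(4-ethoxy-2-oxocyclohex-3-en-1-yl)-1-(methoxycarbonyl)-7-oxo-6-oxabicyclo[3.2.1]octan-8-yl]acetic acid (C9 epimers; that centre left open) | O=C1C=C(OCC)CCC1[C@@]12CCC[C@@](C(=O)OC)(C(=O)O1)[C@H]2CC(=O)O | intermediate
15 | methyl (1R,5S,8R)-5-(4-ethoxy-2-oxocyclohex-3-en-1-yl)-8-(2-methoxy-2-oxoethyl)-7-oxo-6-oxabicyclo[3.2.1]octane-1-carboxylate (C9 epimers; that centre left open) | O=C1C=C(OCC)CCC1[C@@]12CCC[C@@](C(=O)OC)(C(=O)O1)[C@H]2CC(=O)OC | intermediate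
16 | lithium enolate of 15 at the CH2CO2Me group (C6) | [Li+].O=C1C=C(OCC)CCC1[C@@]12CCC[C@@](C(=O)OC)(C(=O)O1)[C@H]2C=C([O-])OC | intermediate (not isolated)
17 | lithium alkoxide of the ring B aldol adduct (C6–C8 bond formed, C8–OLi, enol ether intact; C6, C8, C9 left open) | [Li+].[O-]C12C=C(OCC)CCC1[C@@]13CCC[C@@](C(=O)OC)(C(=O)O1)[C@H]3C2C(=O)OC | intermediate (not isolated)
18 | ring A/B/C enone lactone diester: 13-oxo-8(14)-ene, 19,10-lactone, 7,18-dimethyl ester, 5β-H, 6α-H, 9β-H | C23=CC(=O)CC[C@H]2[C@@]12CCC[C@@](C(=O)OC)(C(=O)O1)[C@H]2[C@@H]3C(=O)OC | intermediate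
19 | tributyl(propa-1,2-dien-1-yl)stannane | C=C=C[Sn](CCCC)(CCCC)CCCC | starting material
20 | 8β-(prop-2-yn-1-yl) 13-ketone lactone diester (as 18 but C8 quaternary, C14 saturated) | C#CC[C@]23CC(=O)CC[C@H]2[C@@]12CCC[C@@](C(=O)OC)(C(=O)O1)[C@H]2[C@@H]3C(=O)OC | intermediate
21 | target gibberellin 7,18-dimethyl ester (as 22 with both acids as methyl esters) | C=C1C[C@]23C[C@@]1(O)CC[C@H]2[C@@]12CCC[C@@](C(=O)OC)(C(=O)O1)[C@H]2[C@@H]3C(=O)OC | intermediate
22 | target gibberellin: 13-hydroxy-20-norgibberell-16-ene-7,18,19-trioic acid 19,10-lactone (5β-H, 6α-H, 9β-H, lactone bridge α, ring D bridge β) | C=C1C[C@]23C[C@@]1(O)CC[C@H]2[C@@]12CCC[C@@](C(=O)O)(C(=O)O1)[C@H]2[C@@H]3C(=O)O | target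

**Totals**
Total step count: 10. Longest linear sequence: 10 steps (furan 1 → target gibberellin 22).

**Three steps most likely to fail, each with a fallback**

Step 3 (the one-pot dearomatisation and asymmetric ring closure). The enantiomeric excess may be eroded by incomplete Z/E equilibration of the iminium ion or by an uncatalysed background Michael addition. The fallback gives up asymmetric catalysis for resolution. It sets out from 6: photooxygenation and Me2S reduction are run as before, but ring A is closed with catalytic 1,8-diazabicyclo[5.4.0]undec-7-ene to give the racemic keto aldehyde F1. Oxidation with NaClO2 gives the racemic keto acid F2. F2 is resolved by crystallising the 1-phenylethylammonium salt of the (R)-acid, salt F3 (amine enantiomer chosen so that this is the diastereomer that crystallises). Acidification of F3 returns to the route at 10.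

Step 7 (ring B closure). Base may remove the C9–H instead and expel the lactone carboxylate, or the enolate may not add to the poorly electrophilic vinylogous-ester carbonyl. The fallback replaces the lithium enolate by an acylammonium enolate made only at C6. It sets out from 14 and skips step 6. The acid is activated with 2-chloro-1-methylpyridinium iodide and i-Pr2NEt in the presence of 4-pyrrolidinopyridine in CH2Cl2, so that nucleophile-catalysed aldol-lactonisation joins C6 to C8 and gives the fused β-lactone F4. Treatment with 1 M HCl in THF hydrolyses the enol ether and opens the β-lactone by elimination to the enone acid F5. Me3SiCHN2 then returns to the route at 18.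

Step 8 (quaternary centre by conjugate propargylation). The allenylstannane may add 1,2 or fail at the fully substituted β-carbon. Some attack from the α face, away from the neighbouring 6β-ester, is also possible, and the fallback does not remove that risk; such an epimer would be separated by chromatography. The fallback uses the more reliable allyl transfer and builds ring D by pinacol closure. It sets out from 18: allyltrimethylsilane and TiCl4 in CH2Cl2 at −78 °C give the 8β-allyl ketone F6 (Hosomi–Sakurai). Ozonolysis with Me2S work-up gives the keto aldehyde F7. SmI2 in THF closes ring D by pinacol coupling to the 13,16-diol F8. Swern oxidation of the secondary alcohol gives the 13-hydroxy-16-ketone F9. Methylenation with Ph3P=CH2 returns to the route at 21.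

**Further compounds**
F1 | step 3 | racemic dimethyl 3-oxo-2-(2-oxoethyl)cyclohexane-1,1-dicarboxylate | O=C1CCCC(C(=O)OC)(C(=O)OC)C1CC=O
F2 | step 3 | racemic 2-[2,2-bis(methoxycarbonyl)-6-oxocyclohexyl]acetic acid | O=C1CCCC(C(=O)OC)(C(=O)OC)C1CC(=O)O
F3 | step 3 | 1-phenylethylammonium 2-[(1R)-2,2-bis(methoxycarbonyl)-6-oxocyclohexyl]acetate (the amine, a single enantiomer, is drawn without its stereodescriptor) | CC([NH3+])c1ccccc1.O=C1CCCC(C(=O)OC)(C(=O)OC)[C@H]1CC(=O)[O-]
F4 | step 7 | β-lactone from C7 to the C8 oxygen with the C6–C8 bond formed (enol ether and 19,10-lactone intact; C6, C8, C9 left open) | O=C1OC23C=C(OCC)CCC2[C@@]24CCC[C@@](C(=O)OC)(C(=O)O2)[C@H]4C13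
F5 | step 7 | enone lactone 7-acid 18-methyl ester (as 18 with free C7 acid) | C23=CC(=O)CC[C@H]2[C@@]12CCC[C@@](C(=O)OC)(C(=O)O1)[C@H]2[C@@H]3C(=O)O
F6 | step 8 | 8β-allyl 13-ketone lactone diester | C=CC[C@]23CC(=O)CC[C@H]2[C@@]12CCC[C@@](C(=O)OC)(C(=O)O1)[C@H]2[C@@H]3C(=O)OC
F7 | step 8 | 13-ketone 16-aldehyde lactone diester | O=CC[C@]23CC(=O)CC[C@H]2[C@@]12CCC[C@@](C(=O)OC)(C(=O)O1)[C@H]2[C@@H]3C(=O)OC
F8 | step 8 | 13,16-dihydroxy-17-nor ring D diol lactone diester (C16 left open) | OC1C[C@]23C[C@@]1(O)CC[C@H]2[C@@]12CCC[C@@](C(=O)OC)(C(=O)O1)[C@H]2[C@@H]3C(=O)OC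
F9 | step 8 | 13-hydroxy-16-oxo-17-nor lactone diester | O=C1C[C@]23C[C@@]1(O)CC[C@H]2[C@@]12CCC[C@@](C(=O)OC)(C(=O)O1)[C@H]2[C@@H]3C(=O)OC
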